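**Strategy.** The 4-hydroxy-5,6-dihydropyran-2-one is read as a dearomatised furan: ring oxygen O1 with its flanking carbons C2 and C6 is the furan oxygen with its α-carbons, C7 and C8 are the furan β-carbons, and C3–C4(O)–C5 is an oxyallyl cation. A [4+3] cycloaddition of furan with the cation from 1,1,3,3-tetrabromoacetone forms C2–C3 and C5–C6 in one event and gives meso 8-oxabicyclo[3.2.1]oct-6-en-3-one. Desymmetrising hydroboration then fixes C6, Baeyer–Villiger cleavage of the C2–C8 bond unveils the lactone and a C8 aldehyde, and a 1,5-anti aldol followed by 1,3-anti reduction relays C12 (from a Brown allylation) to C8 and C10.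

Key step: step 1

Remark: the target is the enol form of a 3-oxo-δ-lactone, and keto and enol forms are treated as one compound. Target numbering is used throughout: ring O1, C2 (lactone C=O), C3, C4 (enol carbon), C5, C6; side chain C7 to C21 with carbinols at C8, C10 and C12.

**Route**

Step 1
Reactants: 1 furan; 2 1,1,3,3-tetrabromoacetone
Product: 5 8-oxabicyclo[3.2.1]oct-6-en-3-one (meso), via 1,3-dibromo-2-oxidoallyl cation 3 (not isolated), via 2,4-dibromo-8-oxabicyclo[3.2.1]oct-6-en-3-one 4 (not isolated)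
Conditions: Zn–Ag couple, furan (excess), THF, −10 °C to rt; then Zn–Cu couple, NH4Cl, MeOH, rt
Reagents that add atoms: none
Why: Zinc reduces one C–Br bond of 2 to a zinc enolate that loses bromide from the other α-carbon, giving the 1,3-dibromo-2-oxyallyl cation 3, a 2π three-carbon unit that adds across C2 and C5 of furan (4π) in a [4+3] cycloaddition; the closest known reaction type is the zinc-mediated polybromoketone–furan cycloaddition itself. This single event forms C2–C3 and C5–C6 (target numbering) and closes the cycloheptenone ring by cycloaddition, which at the same time completes the tetrahydropyran-4-one ring O1–C2–C3–C4–C5–C6 with the furan oxygen as the one-atom bridge. The two bridgehead stereocentres (C2 and C6) are forced cis by the bridge, so 5 is meso and no absolute control is needed at this stage; the C–Br stereocentres of 4 are erased by the Zn–Cu reduction in the same flask. The selectivity needed is cycloaddition over electrophilic substitution at the furan α-position and over self-condensation of the cation, which excess furan, low temperature and the halogen-stabilised cation should secure. Both partners are symmetric, so there is no regiochemical issue.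

Step 2
Reactants: 5 8-oxabicyclo[3.2.1]oct-6-en-3-one
Product: 6 spiro[8-oxabicyclo[3.2.1]oct-6-ene-3,2'-[1,3]dioxolane] (meso)
Conditions: TMSOCH2CH2OTMS, TMSOTf (cat.), CH2Cl2, −78 to −20 °C
Reagents that add atoms: 1,2-bis(trimethylsilyloxy)ethane, C[Si](C)(C)OCCO[Si](C)(C)C
Why: Noyori ketalisation under aprotic conditions should protect the C4 ketone without acid-induced β-elimination of the oxygen bridge, and the product stays meso.

Step 3
Reactants: 6 spiro[8-oxabicyclo[3.2.1]oct-6-ene-3,2'-[1,3]dioxolane]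
Product: 8 (1R,5R,6S)-spiro[8-oxabicyclo[3.2.1]octane-3,2'-[1,3]dioxolan]-6-ol (exo alcohol), via exo-6-(diisopinocampheylboryl) ketal 7 (not isolated)
Conditions: (−)-Ipc2BH [from (+)-α-pinene], THF, −25 °C; then NaOH, H2O2, 0 °C to rt
Reagents that add atoms: hydrogen peroxide, OO
Why: Asymmetric hydroboration from the exo face selects one of the two enantiotopic alkene carbons of meso 6 (sense assigned by analogy with norbornene, the antipodal borane being equally available) and oxidation with retention gives the exo alcohol, so that the bridgehead remote from the carbinol becomes C6 with the R configuration.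

Step 4
Reactants: 8 exo alcohol
Product: 9 (1R,5R)-spiro[8-oxabicyclo[3.2.1]octane-3,2'-[1,3]dioxolan]-6-one
Conditions: (n-Pr)4N[RuO4] (TPAP, cat.), NMO, 4 Å molecular sieves, CH2Cl2, rt
Reagents that add atoms: none
Why: Ley–Griffith oxidation is neutral, so the ketal should survive, and the bridgehead stereocentres cannot epimerise.

Step 5
Reactants: 9 bicyclic ketone
Product: 10 (1S,5S)-spiro[2,9-dioxabicyclo[3.3.1]nonane-7,2'-[1,3]dioxolan]-3-one
Conditions: mCPBA, NaHCO3, CH2Cl2, 0 °C to rt
Reagents that add atoms: 3-chloroperoxybenzoic acid, O=C(OO)c1cccc(Cl)c1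
Why: In this Baeyer–Villiger oxidation the α-oxygenated bridgehead carbon (C2) should migrate in preference to the CH2 group and with retention, which places oxygen between C8 and C2, turns C2 into an acylal carbon and leaves C6 untouched.

Step 6
Reactants: 10 acylal lactone
Product: 11 (2R)-1-[2-(2-hydroxyethyl)-1,3-dioxolan-2-yl]butane-2,4-diol
Conditions: LiAlH4, THF, 0 °C; Na2SO4·10H2O quench
Reagents that add atoms: none
Why: Hydride reduction of the lactone carbonyl (C8) releases the C2 aldehyde from the acylal, which is reduced as well, giving the triol with C6 unchanged and the ketal intact.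

Step 7
Reactants: 11 triol
Product: 13 2-[(7R)-9-oxo-1,4,8-trioxaspiro[4.5]decan-7-yl]acetaldehyde, via lactol aldehyde 12 (not isolated)
Conditions: TEMPO (cat.), PhI(OAc)2 (3.3 equiv), CH2Cl2, rt
Reagents that add atoms: none
Why: The oxoammonium oxidation takes primary alcohols first; the C2 aldehyde is trapped by the C6 hydroxyl as the six-membered lactol 12 and oxidised on to the δ-lactone (oxidative lactonisation of a 1,5-diol), while the C8 alcohol stops at the aldehyde because it has no hydroxyl to close a lactol with and no water is present.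

Step 8
Reactants: 14 decanal
Product: 16 (S)-tridec-1-en-4-ol, via diisopinocampheylborinate ester 15 (not isolated)
Conditions: B-allyldiisopinocampheylborane [from (−)-α-pinene], Et2O, −78 °C; then NaOH, H2O2, 0 °C to rt
Reagents that add atoms: B-allyldiisopinocampheylborane derived from (−)-α-pinene, C=CCB([C@H]1C[C@H]2C[C@@H]([C@@H]1C)C2(C)C)[C@H]1C[C@H]2C[C@@H]([C@@H]1C)C2(C)C
Why: Brown allylation through a chair Zimmerman–Traxler transition state should deliver the allyl group to the Re face of the aldehyde and so set C12 as S under reagent control.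

Step 9
Reactants: 16 (S)-tridec-1-en-4-ol
Product: 17 (S)-4-[(4-methoxybenzyl)oxy]tridec-1-ene
Conditions: NaH, PMBCl, Bu4NI (cat.), THF/DMF, 0 °C to rt
Reagents that add atoms: 4-methoxybenzyl chloride, COc1ccc(CCl)cc1
Why: Williamson etherification installs the benzyl-type ether that a β-oxygen needs in order to exert 1,5-anti induction in step 11 (silyl ethers do not).

Step 10
Reactants: 17 PMB ether
Product: 18 (S)-4-[(4-methoxybenzyl)oxy]tridecan-2-one
Conditions: PdCl2 (cat.), CuCl, O2 (1 atm), DMF/H2O, rt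
Reagents that add atoms: water, O
Why: Tsuji–Wacker oxidation of the terminal alkene (Markovnikov hydroxypalladation, then β-hydride elimination) should give the methyl ketone without touching C12.

Step 11
Reactants: 18 methyl ketone; 13 lactone aldehyde
Product: 21 (7R)-7-[(2S,6S)-2-hydroxy-6-[(4-methoxybenzyl)oxy]-4-oxopentadecyl]-1,4,8-trioxaspiro[4.5]decan-9-one, via dicyclohexylboron enolate 19 (not isolated), via dicyclohexylboron aldolate 20 (not isolated)
Conditions: (c-Hex)2BCl, Et3N, Et2O, 0 °C; then 13, −78 to −20 °C; then MeOH, pH 7 buffer, H2O2, 0 °C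
Reagents that add atoms: none
Why: The methyl-side boron enolate of a β-alkoxy methyl ketone adds to aldehydes with 1,5-anti induction (boat-like transition state organised by the β-oxygen), which should set C8 anti to C12 (R in target numbering) under non-basic conditions that spare the β-acyloxy aldehyde, the lactone and the ketal.

Step 12
Reactants: 21 β-hydroxy ketone
Product: 22 (7R)-7-[(2R,4R,6S)-2,4-dihydroxy-6-[(4-methoxybenzyl)oxy]pentadecyl]-1,4,8-trioxaspiro[4.5]decan-9-one
Conditions: Me4NBH(OAc)3, MeCN/AcOH, −30 °C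
Reagents that add atoms: none
Why: In the Evans–Saksena reduction the C8 hydroxyl binds the borohydride and delivers hydride intramolecularly through a chair transition state, which should give the 1,3-anti diol and so set C10; the lactone is inert to this reagent.

Step 13
Reactants: 22 anti-diol PMB ether
Product: 23 (7R)-7-[(2R,4S,6S)-2,4,6-trihydroxypentadecyl]-1,4,8-trioxaspiro[4.5]decan-9-one
Conditions: DDQ, CH2Cl2/pH 7 buffer, 0 °C
Reagents that add atoms: none
Why: Oxidative cleavage of the PMB ether by DDQ in the presence of water should free the C12 hydroxyl; any p-methoxybenzylidene acetal formed with the neighbouring C10 hydroxyl would be hydrolysed in step 14.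

Step 14
Reactants: 23 triol ketal
Product: 24 (6R)-4-hydroxy-6-[(2R,4S,6S)-2,4,6-trihydroxypentadecyl]-5,6-dihydro-2H-pyran-2-one (target)
Conditions: 1 M aq. HCl, THF, 0 °C to rt
Reagents that add atoms: water, O
Why: Acid hydrolysis of the dioxolane frees the C4 ketone, which enolises to the conjugated 4-hydroxy enol lactone; acid favours the closed δ-lactone and none of the four stereocentres is enolisable or otherwise at risk.

**Compound list**

1 | furan | c1ccoc1 | starting material
2 | 1,1,3,3-tetrabromoacetone | O=C(C(Br)Br)C(Br)Br | starting material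
3 | 1,3-dibromo-2-oxidoallyl cation (zinc-bound oxyallyl, written as zwitterion) | [O-]C(=CBr)[CH+]Br | intermediate (not isolated)
4 | 2,4-dibromo-8-oxabicyclo[3.2.1]oct-6-en-3-one (C–Br epimers) | C1=C[C@@H]2C(Br)C(=O)C(Br)[C@H]1O2 | intermediate (not isolated)
5 | 8-oxabicyclo[3.2.1]oct-6-en-3-one (meso) | C1=C[C@@H]2CC(=O)C[C@H]1O2 | intermediate
6 | spiro[8-oxabicyclo[3.2.1]oct-6-ene-3,2'-[1,3]dioxolane] (meso) | C1=C[C@@H]2CC3(OCCO3)C[C@H]1O2 | intermediate
7 | exo-6-(diisopinocampheylboryl) derivative of the saturated ketal | B([C@@H]1C[C@@H]2C[C@H]([C@H]1C)C2(C)C)([C@@H]1C[C@@H]2C[C@H]([C@H]1C)C2(C)C)[C@H]1C[C@@H]2CC3(OCCO3)C[C@H]1O2 | intermediate (not isolated)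
8 | (1R,5R,6S)-spiro[8-oxabicyclo[3.2.1]octane-3,2'-[1,3]dioxolan]-6-ol (exo) | O[C@H]1C[C@@H]2CC3(OCCO3)C[C@H]1O2 | intermediate
9 | (1R,5R)-spiro[8-oxabicyclo[3.2.1]octane-3,2'-[1,3]dioxolan]-6-one | O=C1C[C@@H]2CC3(OCCO3)C[C@H]1O2 | intermediate
10 | (1S,5S)-spiro[2,9-dioxabicyclo[3.3.1]nonane-7,2'-[1,3]dioxolan]-3-one | O=C1C[C@@H]2CC3(OCCO3)C[C@H](O1)O2 | intermediate
11 | (2R)-1-[2-(2-hydroxyethyl)-1,3-dioxolan-2-yl]butane-2,4-diol | OCC[C@@H](O)CC1(CCO)OCCO1 | intermediate
12 | 2-[(7R)-9-hydroxy-1,4,8-trioxaspiro[4.5]decan-7-yl]acetaldehyde (lactol, anomers) | O=CC[C@@H]1CC2(OCCO2)CC(O)O1 | intermediate (not isolated)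
13 | 2-[(7R)-9-oxo-1,4,8-trioxaspiro[4.5]decan-7-yl]acetaldehyde | O=CC[C@@H]1CC2(OCCO2)CC(=O)O1 | intermediate
14 | decanal | CCCCCCCCCC=O | starting material
15 | (S)-tridec-1-en-4-yl diisopinocampheylborinate | CCCCCCCCC[C@H](OB([C@H]1C[C@H]2C[C@@H]([C@@H]1C)C2(C)C)[C@H]1C[C@H]2C[C@@H]([C@@H]1C)C2(C)C)CC=C | intermediate (not isolated)
16 | (S)-tridec-1-en-4-ol | CCCCCCCCC[C@H](O)CC=C | intermediate
17 | (S)-4-[(4-methoxybenzyl)oxy]tridec-1-ene | CCCCCCCCC[C@H](OCc1ccc(OC)cc1)CC=C | intermediate
18 | (S)-4-[(4-methoxybenzyl)oxy]tridecan-2-one | CCCCCCCCC[C@H](OCc1ccc(OC)cc1)CC(C)=O | intermediate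
19 | dicyclohexylboron enolate of 18 (methyl side) | CCCCCCCCC[C@H](OCc1ccc(OC)cc1)CC(=C)OB(C1CCCCC1)C1CCCCC1 | intermediate (not isolated)
20 | dicyclohexylboron aldolate of 21 | CCCCCCCCC[C@H](OCc1ccc(OC)cc1)CC(=O)C[C@@H](OB(C1CCCCC1)C1CCCCC1)C[C@@H]1CC2(OCCO2)CC(=O)O1 | intermediate (not isolated)
21 | (7R)-7-[(2S,6S)-2-hydroxy-6-[(4-methoxybenzyl)oxy]-4-oxopentadecyl]-1,4,8-trioxaspiro[4.5]decan-9-one | CCCCCCCCC[C@H](OCc1ccc(OC)cc1)CC(=O)C[C@@H](O)C[C@@H]1CC2(OCCO2)CC(=O)O1 | intermediate
22 | (7R)-7-[(2R,4R,6S)-2,4-dihydroxy-6-[(4-methoxybenzyl)oxy]pentadecyl]-1,4,8-trioxaspiro[4.5]decan-9-one | CCCCCCCCC[C@H](OCc1ccc(OC)cc1)C[C@H](O)C[C@@H](O)C[C@@H]1CC2(OCCO2)CC(=O)O1 | intermediate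
23 | (7R)-7-[(2R,4S,6S)-2,4,6-trihydroxypentadecyl]-1,4,8-trioxaspiro[4.5]decan-9-one | CCCCCCCCC[C@H](O)C[C@H](O)C[C@@H](O)C[C@@H]1CC2(OCCO2)CC(=O)O1 | intermediate
24 | (6R)-4-hydroxy-6-[(2R,4S,6S)-2,4,6-trihydroxypentadecyl]-5,6-dihydro-2H-pyran-2-one | CCCCCCCCC[C@H](O)C[C@H](O)C[C@@H](O)C[C@@H]1CC(O)=CC(=O)O1 | target

**Step count.** Total: 14 steps. Longest linear sequence: 11 steps (steps 1 to 7, then 11 to 14); steps 8 to 10 build the side-chain ketone.

**Steps most likely to fail**

1. Step 7. The one-flask triple oxidation may go astray: the secondary C6 hydroxyl could be oxidised before the lactol closes, the C8 aldehyde could be over-oxidised, or the lactone oxygen could be lost by β-elimination from the β-acyloxy aldehyde. The fallback differentiates C2 and C8 at the acylal stage instead of reducing everything and re-oxidising. It sets out from 10. Opening of the acylal lactone with MeNH(OMe)·HCl and i-PrMgCl (THF, −20 °C) should give N-methoxy-N-methyl-2-[(7S)-9-hydroxy-1,4,8-trioxaspiro[4.5]decan-7-yl]acetamide F1. Fétizon oxidation (Ag2CO3 on Celite, toluene, reflux), which is selective for lactols, should then give N-methoxy-N-methyl-2-[(7S)-9-oxo-1,4,8-trioxaspiro[4.5]decan-7-yl]acetamide F2. Reduction of the amide with Cp2Zr(H)Cl (THF, rt), which leaves lactones alone, should give the aldehyde, and the fallback comes back to the route at 13.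

2. Step 11. Facial selectivity may erode through mismatched double stereodifferentiation (1,5-induction of the enolate against the β-acyloxy stereocentre of the aldehyde), and the aldehyde may enolise or eliminate. The fallback replaces the convergent aldol union by linear, reagent-controlled chain growth from the ring. It sets out from 13. Brown allylation with the same (−)-α-pinene-derived B-allyldiisopinocampheylborane (Et2O, −78 °C, buffered NaBO3 work-up) should give (7R)-7-[(2R)-2-hydroxypent-4-en-1-yl]-1,4,8-trioxaspiro[4.5]decan-9-one F3. PMB trichloroacetimidate with La(OTf)3 (cat.) should give the PMB ether (7R)-7-[(2R)-2-[(4-methoxybenzyl)oxy]pent-4-en-1-yl]-1,4,8-trioxaspiro[4.5]decan-9-one F4. Tsuji–Wacker oxidation (PdCl2, CuCl, O2, DMF/H2O) should give the methyl ketone (7R)-7-[(2S)-2-[(4-methoxybenzyl)oxy]-4-oxopentyl]-1,4,8-trioxaspiro[4.5]decan-9-one F5. Its (c-Hex)2B enolate should add to decanal 14 with 1,5-anti induction from C8 to give (7R)-7-[(2S,6S)-6-hydroxy-2-[(4-methoxybenzyl)oxy]-4-oxopentadecyl]-1,4,8-trioxaspiro[4.5]decan-9-one F6. Narasaka–Prasad reduction (Et2BOMe, NaBH4, THF/MeOH, −78 °C) should set C10 syn to C12 and give (7R)-7-[(2R,4S,6S)-4,6-dihydroxy-2-[(4-methoxybenzyl)oxy]pentadecyl]-1,4,8-trioxaspiro[4.5]decan-9-one F7. DDQ (CH2Cl2/pH 7 buffer) then removes the PMB group, and the fallback comes back to the route at 23.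

3. Step 3. The chiral borane may discriminate poorly between the enantiotopic alkene carbons of the ketal substrate, or the sense of induction may differ from the norbornene analogy. The fallback replaces reagent-controlled desymmetrisation by enzymatic kinetic resolution. It sets out from 6. Hydroboration with BH3·THF and NaOH/H2O2 oxidation should give the racemic exo alcohol, that is 8 together with its enantiomer (1S,5S,6R)-spiro[8-oxabicyclo[3.2.1]octane-3,2'-[1,3]dioxolan]-6-ol F8. Lipase-catalysed acylation (Candida antarctica lipase B, vinyl acetate, MTBE) is expected by the Kazlauskas rule to acetylate the 6R enantiomer to (1S,5S,6R)-spiro[8-oxabicyclo[3.2.1]octane-3,2'-[1,3]dioxolan]-6-yl acetate F9. The unreacted 6S alcohol is separated by chromatography, and the fallback comes back to the route at 8.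

**Further compounds**

F1 | step 7 | N-methoxy-N-methyl-2-[(7S)-9-hydroxy-1,4,8-trioxaspiro[4.5]decan-7-yl]acetamide | CON(C)C(=O)C[C@@H]1CC2(OCCO2)CC(O)O1
F2 | step 7 | N-methoxy-N-methyl-2-[(7S)-9-oxo-1,4,8-trioxaspiro[4.5]decan-7-yl]acetamide | CON(C)C(=O)C[C@@H]1CC2(OCCO2)CC(=O)O1
F3 | step 11 | (7R)-7-[(2R)-2-hydroxypent-4-en-1-yl]-1,4,8-trioxaspiro[4.5]decan-9-one | C=CC[C@@H](O)C[C@@H]1CC2(OCCO2)CC(=O)O1
F4 | step 11 | (7R)-7-[(2R)-2-[(4-methoxybenzyl)oxy]pent-4-en-1-yl]-1,4,8-trioxaspiro[4.5]decan-9-one | C=CC[C@@H](OCc1ccc(OC)cc1)C[C@@H]1CC2(OCCO2)CC(=O)O1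
F5 | step 11 | (7R)-7-[(2S)-2-[(4-methoxybenzyl)oxy]-4-oxopentyl]-1,4,8-trioxaspiro[4.5]decan-9-one | CC(=O)C[C@@H](OCc1ccc(OC)cc1)C[C@@H]1CC2(OCCO2)CC(=O)O1
F6 | step 11 | (7R)-7-[(2S,6S)-6-hydroxy-2-[(4-methoxybenzyl)oxy]-4-oxopentadecyl]-1,4,8-trioxaspiro[4.5]decan-9-one | CCCCCCCCC[C@H](O)CC(=O)C[C@@H](OCc1ccc(OC)cc1)C[C@@H]1CC2(OCCO2)CC(=O)O1
F7 | step 11 | (7R)-7-[(2R,4S,6S)-4,6-dihydroxy-2-[(4-methoxybenzyl)oxy]pentadecyl]-1,4,8-trioxaspiro[4.5]decan-9-one | CCCCCCCCC[C@H](O)C[C@H](O)C[C@@H](OCc1ccc(OC)cc1)C[C@@H]1CC2(OCCO2)CC(=O)O1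
F8 | step 3 | (1S,5S,6R)-spiro[8-oxabicyclo[3.2.1]octane-3,2'-[1,3]dioxolan]-6-ol | O[C@@H]1C[C@H]2CC3(OCCO3)C[C@@H]1O2
F9 | step 3 | (1S,5S,6R)-spiro[8-oxabicyclo[3.2.1]octane-3,2'-[1,3]dioxolan]-6-yl acetate | CC(=O)O[C@@H]1C[C@H]2CC3(OCCO3)C[C@@H]1O2
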